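The cyclohexane ring is closed by joining the ring CH that carries the 3-hydroxypropyl arm to the ring sp2 carbon of the exocyclic C=C(CH3)CHO unit. The precursor is acyclic there: a Z-enol triflate of an α-methyl β-keto ester tethered to a (Z)-homoallylic alcohol on the quaternary carbon. A 6-exo redox-relay Heck cyclisation forms the bond, sets the CH stereocentre, carries the triflate geometry into the tetrasubstituted alkene and walks palladium down the arm to its oxygen-bearing carbon, four bonds from the ring sp2 carbon, which emerges as an aldehyde. The vicinal quaternary and tertiary centres come from one catalytic allylboration; the side chain is joined by B-alkyl Suzuki coupling.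

Key step: step 13

Assumption: the absolute sense of induction of the chiral catalysts in steps 4, 8 and 13 is assigned by analogy with the closest models; if a model run shows the opposite sense the mirror-image ligand is used, the relative configuration being independent of it.

Step 1
Reactants: 1 (S)-citronellal
Product: 3 (3S)-3,7-dimethyloct-6-en-1-yne, via alkenyl nonaflate 2 (not isolated)
Conditions: C4F9SO2F (1.3 equiv), P2-Et phosphazene base (2.5 equiv), DMF, −20 °C → rt
Reagents that add atoms: none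
Why: One-pot aldehyde-to-alkyne conversion (enolate O-sulfonylation, then E2 elimination of the alkenyl sulfonate) should keep both carbons of the CH2CHO unit and leave the chiral-pool β-stereocentre untouched.

Step 2
Reactants: 4 prop-2-yn-1-ol
Product: 6 (E)-3-iodo-2-methylprop-2-en-1-ol, via alkenylalane 5 (not isolated)
Conditions: Me3Al (3 equiv), Cp2ZrCl2 (0.25 equiv), CH2Cl2, 0 °C → rt; then I2, THF, −30 → 0 °C
Reagents that add atoms: trimethylaluminium C[Al](C)C; iodine II
Why: Negishi zirconium-catalysed carboalumination adds CH3 and Al syn across the alkyne with Al at the terminus, and iodinolysis with retention should give the E-iodide.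

Step 3
Reactants: 6 (E)-3-iodo-2-methylprop-2-en-1-ol
Product: 7 (E)-3-iodo-2-methylprop-2-enal
Conditions: MnO2 (15 equiv), CH2Cl2, rt
Reagents that add atoms: none
Why: Allylic alcohol oxidation with activated MnO2 should proceed without isomerising the alkene.

Step 4
Reactants: 3 (3S)-3,7-dimethyloct-6-en-1-yne; 7 (E)-3-iodo-2-methylprop-2-enal
Product: 10 (1E,3S,4E,6S)-1-iodo-2,6,10-trimethylundeca-1,4,9-trien-3-ol, via alkenylborane 8 (not isolated), via alkenylzinc 9 (not isolated)
Conditions: Cy2BH (1.05 equiv), toluene, 0 °C → rt; Me2Zn (1.2 equiv), −78 °C; (−)-3-exo-morpholinoisoborneol (5 mol%); then 7, −20 → 0 °C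
Reagents that add atoms: none
Why: Syn hydroboration of the terminal alkyne (faster than the trisubstituted alkene) gives the E-alkenylborane, boron-to-zinc exchange follows, and amino alcohol-catalysed asymmetric alkenylzinc 1,2-addition to the Si face of the aldehyde should set the (S)-carbinol under catalyst control.

Step 5
Reactants: 10 (1E,3S,4E,6S)-1-iodo-2,6,10-trimethylundeca-1,4,9-trien-3-ol
Product: 11 tert-butyl{[(1E,3S,4E,6S)-1-iodo-2,6,10-trimethylundeca-1,4,9-trien-3-yl]oxy}dimethylsilane
Conditions: TBSCl (1.3 equiv), imidazole (2.5 equiv), DMF, rt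
Reagents that add atoms: tert-butyldimethylsilyl chloride CC(C)(C)[Si](C)(C)Cl
Why: Silyl ether formation masks the bis-allylic alcohol against the later MnO2 oxidation and against ionisation.

Step 6
Reactants: 12 (E)-3-methylpent-2-en-4-yn-1-ol
Product: 14 (E)-3-methylhept-2-en-4-yne-1,7-diol, via dilithio dianion 13 (not isolated)
Conditions: n-BuLi (2.1 equiv), THF/DMPU, −78 → −20 °C; ethylene oxide (1.5 equiv), −20 °C → rt; H2O
Reagents that add atoms: ethylene oxide C1CO1
Why: In the alkoxide–acetylide dianion the acetylide carbon is the more nucleophilic site and should open the epoxide (acetylide alkylation) without touching the E-alkene.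

Step 7
Reactants: 14 (E)-3-methylhept-2-en-4-yne-1,7-diol
Product: 15 [(2E)-7-hydroxy-3-methylhept-2-en-4-yn-1-yl]boronic acid
Conditions: B2(OH)4 (1.2 equiv), Pd(MeCN)4(BF4)2 (2 mol%), DMSO/MeOH, rt; extracted and kept as a degassed toluene solution
Reagents that add atoms: tetrahydroxydiboron OB(O)B(O)O
Why: Palladium-catalysed borylation of allylic alcohols through a π-allyl complex should activate only the allylic hydroxyl, place boron on the unhindered CH2 terminus and keep the E geometry.

Step 8
Reactants: 15 [(2E)-7-hydroxy-3-methylhept-2-en-4-yn-1-yl]boronic acid; 16 methyl 4-oxopentanoate (methyl levulinate)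
Product: 18 (5S)-5-[(3S)-7-hydroxy-3-methylhept-1-en-4-yn-3-yl]-5-methyldihydrofuran-2(3H)-one, via hydroxy ester 17 (not isolated)
Conditions: (S)-3,3′-Br2-BINOL (20 mol%), t-BuOH (2 equiv), 3 Å MS, toluene, 0 °C → rt; then PPTS (cat.), toluene, 40 °C
Reagents that add atoms: none
Why: BINOL-catalysed asymmetric allylboration of the ketone through a closed six-membered chair transition state forms the quaternary carbon by γ-attack; the E geometry (alkynyl pseudo-equatorial, methyl pseudo-axial) fixes its configuration relative to the tertiary carbinol, the chiral boronate selects the ketone face, and the γ-hydroxy ester then lactonises.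

Step 9
Reactants: 18 (5S)-5-[(3S)-7-hydroxy-3-methylhept-1-en-4-yn-3-yl]-5-methyldihydrofuran-2(3H)-one
Product: 19 (5S)-5-[(3S,4Z)-7-hydroxy-3-methylhepta-1,4-dien-3-yl]-5-methyldihydrofuran-2(3H)-one
Conditions: H2 (1 atm, 1 equiv uptake), Pd/CaCO3 poisoned with Pb(OAc)2, quinoline, EtOAc, rt
Reagents that add atoms: none
Why: Lindlar semihydrogenation adds H2 syn to the alkyne to give the Z-alkene, and the alkyne should bind the poisoned surface in preference to the hindered vinyl group.

Step 10
Reactants: 19 (5S)-5-[(3S,4Z)-7-hydroxy-3-methylhepta-1,4-dien-3-yl]-5-methyldihydrofuran-2(3H)-one; 11 tert-butyl{[(1E,3S,4E,6S)-1-iodo-2,6,10-trimethylundeca-1,4,9-trien-3-yl]oxy}dimethylsilane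
Product: 21 (5S)-5-[(3Z,5S,8E,10S,11E,13S)-10-(tert-butyldimethylsilyloxy)-1-hydroxy-5,9,13,17-tetramethyloctadeca-3,8,11,16-tetraen-5-yl]-5-methyldihydrofuran-2(3H)-one, via B-alkyl-9-BBN adduct 20 (not isolated)
Conditions: 9-BBN-H (2.2 equiv), THF, 0 °C → rt; then 11, Pd(dppf)Cl2 (5 mol%), AsPh3 (10 mol%), Cs2CO3 (3 equiv), DMF/H2O, rt
Reagents that add atoms: none
Why: 9-BBN should hydroborate the monosubstituted vinyl group anti-Markovnikov far faster than the Z-disubstituted alkene, and B-alkyl Suzuki–Miyaura coupling with the E-alkenyl iodide proceeds with retention to give the E-trisubstituted alkene.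

Step 11
Reactants: 21 (the coupled lactone)
Product: 22 ethyl (2RS,6S,7S,10E,12S,13E,15S)-12-(tert-butyldimethylsilyloxy)-6-hydroxy-7-[(1Z)-4-hydroxybut-1-en-1-yl]-2,6,7,11,15,19-hexamethyl-3-oxoicosa-10,13,18-trienoate
Conditions: LiN(i-Pr)2 (3.5 equiv), ethyl propanoate (3.4 equiv), THF, −78 °C; then 21, −78 → −40 °C; AcOH, pH 7 buffer
Reagents that add atoms: ethyl propanoate CCC(=O)OCC
Why: Crossed Claisen acylation of the propanoate enolate by the lactone carbonyl opens the ring to the β-keto ester, which is protected from over-addition as its enolate until the neutral quench.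

Step 12
Reactants: 22 (the β-keto ester)
Product: 24 ethyl (2Z,6S,7S,10E,12S,13E,15S)-12-(tert-butyldimethylsilyloxy)-6-hydroxy-7-[(1Z)-4-hydroxybut-1-en-1-yl]-2,6,7,11,15,19-hexamethyl-3-(trifluoromethylsulfonyloxy)icosa-2,10,13,18-tetraenoate, via sodium enolate 23 (not isolated)
Conditions: NaH (1.05 equiv), THF, 0 °C; PhNTf2 (1.1 equiv), 0 °C → rt
Reagents that add atoms: N-phenylbis(trifluoromethanesulfonimide) O=S(=O)(N(c1ccccc1)S(=O)(=O)C(F)(F)F)C(F)(F)F
Why: One equivalent of base deprotonates only the β-keto ester, and O-sulfonylation of the sodium-chelated Z-enolate (enol triflate formation) should place OTf cis to CO2Et while the neutral hydroxyls do not react with PhNTf2.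

Step 13
Reactants: 24 (the Z-enol triflate)
Product: 25 ethyl (2Z)-2-[(2R,3S,4S)-3-[(3E,5S,6E,8S)-5-(tert-butyldimethylsilyloxy)-4,8,12-trimethyltrideca-3,6,11-trien-1-yl]-4-hydroxy-3,4-dimethyl-2-(3-oxopropyl)cyclohexylidene]propanoate
Conditions: Pd2(dba)3 (5 mol%), (S)-4-tert-butyl-2-[5-(trifluoromethyl)pyridin-2-yl]-4,5-dihydrooxazole (12 mol%), 2,6-di-tert-butyl-4-methylpyridine (1.5 equiv), 3 Å MS, DMA, rt → 40 °C
Reagents that add atoms: none
Why: Zerovalent palladium inserts into the C–OTf bond to give a cationic alkenyl complex of divalent palladium, which adds syn across the tethered Z-alkene with C–C bond formation at the alkene carbon next to the quaternary centre; the alkyl–palladium then walks down the arm by β-hydride elimination and reinsertion until it reaches the carbinol carbon, where release of the aldehyde returns zerovalent palladium and TfOH (taken up by the pyridine base). The closest known reaction type is the redox-relay Heck alkenylation of homoallylic alcohols with alkenyl triflates, here in its ring-forming intramolecular form. The cyclohexane ring closes in the 6-exo-trig mode. The new ring CH stereocentre is set by the alkene face presented in a chair-like insertion transition state in which the arm carbon is pseudo-axial (no A(1,3) strain with the ester) and therefore syn-diaxial to the small hydroxyl and not to the methyl of the carbinol carbon, a bias the matched pyridine-oxazoline ligand should reinforce. The step needs retention of the triflate geometry (ester cis to the new ring bond), which stereospecific insertion secures; 6-exo over 7-endo closure, which ring size and the preference for bonding at the carbon remote from the hydroxyl secure; and relay towards oxygen instead of β-hydride loss from the ring CH, which the strained 1,2-bis(alkylidene)cyclohexane that would result disfavours.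

Step 14
Reactants: 25 (the cyclised aldehyde ester)
Product: 26 (2Z)-2-[(2R,3S,4S)-3-[(3E,5S,6E,8S)-5-(tert-butyldimethylsilyloxy)-4,8,12-trimethyltrideca-3,6,11-trien-1-yl]-4-hydroxy-2-(3-hydroxypropyl)-3,4-dimethylcyclohexylidene]propan-1-ol
Conditions: i-Bu2AlH (7 equiv), CH2Cl2, −78 → 0 °C; aq. potassium sodium tartrate
Reagents that add atoms: none
Why: Aluminium hydride reduction takes the aldehyde to the primary alcohol and the hindered enoate (1,2-reduction) to the allylic alcohol without affecting alkene geometry or the silyl ether.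

Step 15
Reactants: 26 (the triol)
Product: 27 (2Z)-2-[(2R,3S,4S)-3-[(3E,5S,6E,8S)-5-(tert-butyldimethylsilyloxy)-4,8,12-trimethyltrideca-3,6,11-trien-1-yl]-4-hydroxy-2-(3-hydroxypropyl)-3,4-dimethylcyclohexylidene]propanal
Conditions: MnO2 (20 equiv), CH2Cl2, rt
Reagents that add atoms: none
Why: MnO2 oxidises only the allylic primary alcohol; the saturated primary and the tertiary hydroxyl are inert, and the bis-allylic secondary alcohol is masked as its silyl ether.

Step 16
Reactants: 27 (the silyl-protected enal)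
Product: 28 (2Z)-2-[(2R,3S,4S)-4-hydroxy-3-[(3E,5S,6E,8S)-5-hydroxy-4,8,12-trimethyltrideca-3,6,11-trien-1-yl]-2-(3-hydroxypropyl)-3,4-dimethylcyclohexylidene]propanal
Conditions: Bu4NF (2 equiv), AcOH (2 equiv), THF, 0 °C → rt
Reagents that add atoms: none
Why: Buffered fluoride desilylation should free the bis-allylic alcohol without acid ionisation of that centre or base-induced isomerisation of the enal.

Compound list
1 | (S)-citronellal, (3S)-3,7-dimethyloct-6-enal | CC(C)=CCC[C@H](C)CC=O | starting material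
2 | (3S)-3,7-dimethylocta-1,6-dien-1-yl nonafluorobutanesulfonate (E/Z, formed in situ) | CC(C)=CCC[C@H](C)C=COS(=O)(=O)C(F)(F)C(F)(F)C(F)(F)C(F)(F)F | intermediate
3 | (3S)-3,7-dimethyloct-6-en-1-yne | CC(C)=CCC[C@H](C)C#C | intermediate
4 | prop-2-yn-1-ol | C#CCO | starting material
5 | (E)-alkenylalane, dimethylaluminium alkoxide of (E)-3-(dimethylalumanyl)-2-methylprop-2-en-1-ol (formed in situ) | C[Al](C)OC/C(C)=C/[Al](C)C | intermediate
6 | (E)-3-iodo-2-methylprop-2-en-1-ol | OC/C(C)=C/I | intermediate
7 | (E)-3-iodo-2-methylprop-2-enal | O=C/C(C)=C/I | intermediate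
8 | dicyclohexyl[(1E,3S)-3,7-dimethylocta-1,6-dien-1-yl]borane (formed in situ) | CC(C)=CCC[C@H](C)/C=C/B(C1CCCCC1)C1CCCCC1 | intermediate
9 | [(1E,3S)-3,7-dimethylocta-1,6-dien-1-yl](methyl)zinc (formed in situ) | CC(C)=CCC[C@H](C)/C=C/[Zn]C | intermediate
10 | (1E,3S,4E,6S)-1-iodo-2,6,10-trimethylundeca-1,4,9-trien-3-ol | CC(C)=CCC[C@H](C)/C=C/[C@H](O)/C(C)=C/I | intermediate
11 | tert-butyl{[(1E,3S,4E,6S)-1-iodo-2,6,10-trimethylundeca-1,4,9-trien-3-yl]oxy}dimethylsilane | CC(C)=CCC[C@H](C)/C=C/[C@H](O[Si](C)(C)C(C)(C)C)/C(C)=C/I | intermediate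
12 | (E)-3-methylpent-2-en-4-yn-1-ol | OC/C=C(\C)C#C | starting material
13 | dilithium alkoxide acetylide of 12 (formed in situ) | [Li]OC/C=C(\C)C#C[Li] | intermediate
14 | (E)-3-methylhept-2-en-4-yne-1,7-diol | OC/C=C(\C)C#CCCO | intermediate
15 | [(2E)-7-hydroxy-3-methylhept-2-en-4-yn-1-yl]boronic acid | OB(O)C/C=C(\C)C#CCCO | intermediate
16 | methyl 4-oxopentanoate (methyl levulinate) | CC(=O)CCC(=O)OC | starting material
17 | methyl (4S,5S)-4-hydroxy-5-(4-hydroxybut-1-yn-1-yl)-4,5-dimethylhept-6-enoate (formed in situ) | C=C[C@@](C)(C#CCCO)[C@@](C)(O)CCC(=O)OC | intermediate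
18 | (5S)-5-[(3S)-7-hydroxy-3-methylhept-1-en-4-yn-3-yl]-5-methyldihydrofuran-2(3H)-one | C=C[C@@](C)(C#CCCO)[C@]1(C)CCC(=O)O1 | intermediate
19 | (5S)-5-[(3S,4Z)-7-hydroxy-3-methylhepta-1,4-dien-3-yl]-5-methyldihydrofuran-2(3H)-one | C=C[C@@](C)(/C=C\CCO)[C@]1(C)CCC(=O)O1 | intermediate
20 | B-alkyl-9-borabicyclo[3.3.1]nonane adduct of 19, boron on the terminal carbon of the former vinyl group (formed in situ) | B1(C2CCCC1CCC2)CC[C@@](C)(/C=C\CCO)[C@]1(C)CCC(=O)O1 | intermediate
21 | (5S)-5-[(3Z,5S,8E,10S,11E,13S)-10-(tert-butyldimethylsilyloxy)-1-hydroxy-5,9,13,17-tetramethyloctadeca-3,8,11,16-tetraen-5-yl]-5-methyldihydrofuran-2(3H)-one | CC(C)=CCC[C@H](C)/C=C/[C@H](O[Si](C)(C)C(C)(C)C)/C(C)=C/CC[C@@](C)(/C=C\CCO)[C@]1(C)CCC(=O)O1 | intermediate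
22 | ethyl (2RS,6S,7S,10E,12S,13E,15S)-12-(tert-butyldimethylsilyloxy)-6-hydroxy-7-[(1Z)-4-hydroxybut-1-en-1-yl]-2,6,7,11,15,19-hexamethyl-3-oxoicosa-10,13,18-trienoate | CC(C)=CCC[C@H](C)/C=C/[C@H](O[Si](C)(C)C(C)(C)C)/C(C)=C/CC[C@@](C)(/C=C\CCO)[C@@](C)(O)CCC(=O)C(C)C(=O)OCC | intermediate
23 | sodium Z-enolate of 22 (formed in situ) | CC(C)=CCC[C@H](C)/C=C/[C@H](O[Si](C)(C)C(C)(C)C)/C(C)=C/CC[C@@](C)(/C=C\CCO)[C@@](C)(O)CC/C([O-])=C(\C)C(=O)OCC.[Na+] | intermediate
24 | ethyl (2Z,6S,7S,10E,12S,13E,15S)-12-(tert-butyldimethylsilyloxy)-6-hydroxy-7-[(1Z)-4-hydroxybut-1-en-1-yl]-2,6,7,11,15,19-hexamethyl-3-(trifluoromethylsulfonyloxy)icosa-2,10,13,18-tetraenoate | CC(C)=CCC[C@H](C)/C=C/[C@H](O[Si](C)(C)C(C)(C)C)/C(C)=C/CC[C@@](C)(/C=C\CCO)[C@@](C)(O)CC/C(OS(=O)(=O)C(F)(F)F)=C(\C)C(=O)OCC | intermediate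
25 | ethyl (2Z)-2-[(2R,3S,4S)-3-[(3E,5S,6E,8S)-5-(tert-butyldimethylsilyloxy)-4,8,12-trimethyltrideca-3,6,11-trien-1-yl]-4-hydroxy-3,4-dimethyl-2-(3-oxopropyl)cyclohexylidene]propanoate | CC(C)=CCC[C@H](C)/C=C/[C@H](O[Si](C)(C)C(C)(C)C)/C(C)=C/CC[C@@]1(C)[C@H](CCC=O)/C(=C(/C)C(=O)OCC)CC[C@]1(C)O | intermediate
26 | (2Z)-2-[(2R,3S,4S)-3-[(3E,5S,6E,8S)-5-(tert-butyldimethylsilyloxy)-4,8,12-trimethyltrideca-3,6,11-trien-1-yl]-4-hydroxy-2-(3-hydroxypropyl)-3,4-dimethylcyclohexylidene]propan-1-ol | CC(C)=CCC[C@H](C)/C=C/[C@H](O[Si](C)(C)C(C)(C)C)/C(C)=C/CC[C@@]1(C)[C@H](CCCO)/C(=C(/C)CO)CC[C@]1(C)O | intermediate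
27 | (2Z)-2-[(2R,3S,4S)-3-[(3E,5S,6E,8S)-5-(tert-butyldimethylsilyloxy)-4,8,12-trimethyltrideca-3,6,11-trien-1-yl]-4-hydroxy-2-(3-hydroxypropyl)-3,4-dimethylcyclohexylidene]propanal | CC(C)=CCC[C@H](C)/C=C/[C@H](O[Si](C)(C)C(C)(C)C)/C(C)=C/CC[C@@]1(C)[C@H](CCCO)/C(=C(/C)C=O)CC[C@]1(C)O | intermediate
28 | (2Z)-2-[(2R,3S,4S)-4-hydroxy-3-[(3E,5S,6E,8S)-5-hydroxy-4,8,12-trimethyltrideca-3,6,11-trien-1-yl]-2-(3-hydroxypropyl)-3,4-dimethylcyclohexylidene]propanal | CC(C)=CCC[C@H](C)/C=C/[C@H](O)/C(C)=C/CC[C@@]1(C)[C@H](CCCO)/C(=C(/C)C=O)CC[C@]1(C)O | target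

Total step count: 16.
Longest linear sequence: 11 steps (steps 6 to 16, from 12 to 28).

Steps most likely to fail

Step 13. Insertion at the alkene carbon next to the quaternary centre may be slow, which would allow 7-endo insertion, early loss of the palladium hydride from the chain, or poor facial selectivity. Fallback: from 24, ring closure and relay are decoupled. A conventional base-terminated cationic Heck cyclisation (Pd(OAc)2, (R)-BINAP, 1,2,2,6,6-pentamethylpiperidine, toluene, 60 °C) lets the diphosphine control the alkene face and the amine remove the palladium hydride after the first β-hydride elimination, to give the ring-closed (E)-allylic alcohol F1. The primary allylic alcohol is then isomerised to the aldehyde in a separate redox isomerisation with [Ir(cod)(PCy3)(py)]PF6 (activated with H2, then degassed, THF, rt), which rejoins the route at 25.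

Step 8. Discrimination between the methyl group and the ester-bearing arm of an aliphatic ketone in the catalyst-bound transition state may be poor, eroding enantio- and diastereoselectivity. Fallback: from 15 and 16, the allylboration is run without the chiral diol (toluene, 3 Å MS, rt). The closed chair transition state alone still fixes the relative configuration, so 18 should form as a racemate together with the mirror-image lactone F3 (through the mirror-image hydroxy ester F2). The enantiomers are separated by preparative chromatography on a chiral stationary phase (amylose tris(3,5-dimethylphenylcarbamate), supercritical CO2/MeOH), and the route is rejoined at 18.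

Step 12. The tertiary hydroxyl may attack the newly activated enol derivative in a 5-exo addition–elimination with loss of triflate, or the Z geometry may erode. Fallback: from 22, both hydroxyls are first capped (TMSCl, imidazole, DMF, 0 °C → rt) to give the bis(trimethylsilyl) ether F4, which is converted as before (NaH; PhNTf2, THF) into the silylated Z-enol triflate F5. Brief treatment with citric acid in MeOH at 0 °C then frees both hydroxyls and rejoins the route at 24.

Further compounds
F1 | step 13 | ethyl (2Z)-2-[(2R,3S,4S)-3-[(3E,5S,6E,8S)-5-(tert-butyldimethylsilyloxy)-4,8,12-trimethyltrideca-3,6,11-trien-1-yl]-4-hydroxy-2-[(1E)-3-hydroxyprop-1-en-1-yl]-3,4-dimethylcyclohexylidene]propanoate | CC(C)=CCC[C@H](C)/C=C/[C@H](O[Si](C)(C)C(C)(C)C)/C(C)=C/CC[C@@]1(C)[C@H](/C=C/CO)/C(=C(/C)C(=O)OCC)CC[C@]1(C)O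
F2 | step 8 | methyl (4R,5R)-4-hydroxy-5-(4-hydroxybut-1-yn-1-yl)-4,5-dimethylhept-6-enoate (mirror image of 17) | C=C[C@](C)(C#CCCO)[C@](C)(O)CCC(=O)OC
F3 | step 8 | (5R)-5-[(3R)-7-hydroxy-3-methylhept-1-en-4-yn-3-yl]-5-methyldihydrofuran-2(3H)-one (mirror image of 18) | C=C[C@](C)(C#CCCO)[C@@]1(C)CCC(=O)O1
F4 | step 12 | bis(trimethylsilyl) ether of 22 (tertiary and primary hydroxyl silylated) | CC(C)=CCC[C@H](C)/C=C/[C@H](O[Si](C)(C)C(C)(C)C)/C(C)=C/CC[C@@](C)(/C=C\CCO[Si](C)(C)C)[C@@](C)(O[Si](C)(C)C)CCC(=O)C(C)C(=O)OCC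
F5 | step 12 | bis(trimethylsilyl) ether of Z-enol triflate 24 | CC(C)=CCC[C@H](C)/C=C/[C@H](O[Si](C)(C)C(C)(C)C)/C(C)=C/CC[C@@](C)(/C=C\CCO[Si](C)(C)C)[C@@](C)(O[Si](C)(C)C)CC/C(OS(=O)(=O)C(F)(F)F)=C(\C)C(=O)OCC
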